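The ten-membered carbocycle is traced back to a cyclohex-2-enol: the cis C4–C5 epoxide is read as the ring alkene of a six-membered ring closed across C1–C6, with C6 (OH, E-2-alkoxyvinyl) and C1 (OMe, isopropenyl) bearing trans alkenyl groups. A single anionic oxy-Cope shift forms C8–C9, breaks C1–C6, enlarges the six-membered ring to the ten-membered one, transfers the C1/C6 chirality to C8, keeps C4=C5 cis, and delivers the C6 ketone (as its C7 enolate) and the C1 ketone (as an enol ether) in differentiated form. The butenolide on C6–C7, the epoxide and both esters are then set from C8 by substrate control.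

Key step: step 9

Assumption: atoms carry the germacrane-type locants of the target throughout (ring C1–C10, lactone carbons C11–C13, C14 = 10-methyl, C15 = 4-methyl), and the (10R) centre alpha to the C1 ketone is taken to be the thermodynamically preferred one, so it is set by equilibration.

Step 1
Reactants: 1 4,4-dimethoxycyclohexa-2,5-dien-1-one; 2 isopropenylmagnesium bromide
Product: 3 4,4-dimethoxy-1-(prop-1-en-2-yl)cyclohexa-2,5-dien-1-ol
Conditions: THF, −78 → 0 °C; then H2O
Reagents that add atoms: none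
Why: Grignard 1,2-addition to the only free carbonyl of the quinone monoketal gives the tertiary bis-allylic alcohol; the product is achiral, so no stereocontrol is needed.

Step 2
Reactants: 3 4,4-dimethoxy-1-(prop-1-en-2-yl)cyclohexa-2,5-dien-1-ol
Product: 5 4-methoxy-4-(prop-1-en-2-yl)cyclohexa-2,5-dien-1-one, via trimethoxy diene 4 (not isolated)
Conditions: NaH, MeI, THF, 0 → 23 °C; then 1 M aq. HCl, 0 °C
Reagents that add atoms: iodomethane (CI); water (O)
Why: Williamson methylation of the tertiary alkoxide followed by hydrolysis of the dimethyl ketal, which is far more labile than the tertiary methyl ether, unveils the prochiral 4,4-disubstituted cyclohexadienone.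

Step 3
Reactants: 5 4-methoxy-4-(prop-1-en-2-yl)cyclohexa-2,5-dien-1-one
Product: 6 (S)-4-methoxy-4-(prop-1-en-2-yl)cyclohex-2-en-1-one
Conditions: Cu(OAc)2 (5 mol %), DTBM-SEGPHOS (5.5 mol %), (EtO)2MeSiH, tBuOH, toluene, −20 °C
Reagents that add atoms: none
Why: Ligand-controlled copper hydride conjugate reduction (monovalent copper hydride generated from the divalent copper salt and the silane) of one of the two enantiotopic enone arms desymmetrises the dienone and thereby fixes the quaternary carbon; the ligand antipode that delivers the (S)-enone is the one to be used.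

Step 4
Reactants: 6 (S)-4-methoxy-4-(prop-1-en-2-yl)cyclohex-2-en-1-one
Product: 7 (4S)-4-methoxy-1-methyl-4-(prop-1-en-2-yl)cyclohex-2-en-1-ol
Conditions: MeLi, Et2O, −78 °C; then H2O
Reagents that add atoms: methyllithium ([Li]C)
Why: Organolithium 1,2-addition to the enone carbonyl; the new carbinol centre is removed in step 5, so both epimers are carried on.

Step 5
Reactants: 7 (4S)-4-methoxy-1-methyl-4-(prop-1-en-2-yl)cyclohex-2-en-1-ol
Product: 8 (R)-6-methoxy-3-methyl-6-(prop-1-en-2-yl)cyclohex-2-en-1-one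
Conditions: pyridinium chlorochromate [C5H5NH][CrO3Cl], 4 Å molecular sieves, CH2Cl2, 23 °C
Reagents that add atoms: pyridinium chlorochromate ([O-][Cr](=O)(=O)Cl.c1cc[nH+]cc1)
Why: Babler–Dauben oxidative transposition: the chromate ester of the tertiary allylic alcohol undergoes a [3,3] shift and the transposed chromate is oxidised, which moves the carbonyl next to the quaternary carbon without touching that centre.

Step 6
Reactants: 9 4-methoxybenzyl alcohol; 10 trichloroethylene
Product: 11 1-{[(E)-1,2-dichloroethenyl]oxymethyl}-4-methoxybenzene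
Conditions: KH, THF, 0 → 23 °C
Reagents that add atoms: none
Why: Addition–elimination of the potassium alkoxide on trichloroethylene (through dichloroacetylene) is the standard route to (E)-1,2-dichlorovinyl ethers, the stable precursors of alkoxyacetylides.

Step 7
Reactants: 11 1-{[(E)-1,2-dichloroethenyl]oxymethyl}-4-methoxybenzene; 8 (R)-6-methoxy-3-methyl-6-(prop-1-en-2-yl)cyclohex-2-en-1-one
Product: 14 (1R,6R)-6-methoxy-1-{[(4-methoxybenzyl)oxy]ethynyl}-3-methyl-6-(prop-1-en-2-yl)cyclohex-2-en-1-ol, via lithium alkoxyacetylide 12 (not isolated), via bromomagnesium alkoxyacetylide 13 (not isolated)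
Conditions: nBuLi (2.1 equiv), THF, −78 → −40 °C; MgBr2·OEt2, −78 °C; then 8, THF–Et2O, −78 → −20 °C; then H2O
Reagents that add atoms: none
Why: Dehydrochlorination and chlorine–lithium exchange give the alkoxyacetylide, which after transmetallation adds to the ketone under Cram chelation control (Arens–van Dorp type alkynylation): magnesium bridges the carbonyl and methoxy oxygens, the isopropenyl group is thereby pseudo-axial, and the small linear nucleophile enters the opposite face, so the carbon substituents on C6 and C1 end up trans.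

Step 8
Reactants: 14 (1R,6R)-6-methoxy-1-{[(4-methoxybenzyl)oxy]ethynyl}-3-methyl-6-(prop-1-en-2-yl)cyclohex-2-en-1-ol
Product: 15 (1R,6R)-6-methoxy-1-{(E)-2-[(4-methoxybenzyl)oxy]ethenyl}-3-methyl-6-(prop-1-en-2-yl)cyclohex-2-en-1-ol
Conditions: LiAlH4, THF, 0 → 23 °C; then aq. KNaC4H4O6
Reagents that add atoms: none
Why: Hydroxyl-directed trans-hydroalumination of the propargylic alcohol and protonolysis on work-up give the (E)-enol ether; the isolated alkenes and the methyl ether are not reduced.

Step 9
Reactants: 15 (1R,6R)-6-methoxy-1-{(E)-2-[(4-methoxybenzyl)oxy]ethenyl}-3-methyl-6-(prop-1-en-2-yl)cyclohex-2-en-1-ol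
Product: 18 (2Z,6Z,9S)-6-methoxy-9-[(4-methoxybenzyl)oxy]-3,7-dimethylcyclodeca-2,6-dien-1-one, via potassium alkoxide 16 (not isolated), via potassium enolate 17 (not isolated)
Conditions: KH, 18-crown-6, THF, 0 → 23 °C; then AcOH, THF, −78 °C
Reagents that add atoms: none
Why: KH/18-crown-6 gives the dissociated potassium alkoxide 16, whose oxygen weakens the adjacent C1–C6 bond so that a concerted suprafacial [3,3] sigmatropic shift of the C8=C7–C6–C1–C10=C9 hexadiene takes place at or below room temperature (anionic oxy-Cope rearrangement; closest known case: ring enlargement of trans-1,2-dialkenylcyclohexan-1-olates to cyclodec-5-enones). The ten-membered ring is closed by ring expansion, not by an exo or endo cyclisation: the new C8–C9 sigma bond links the two alkene termini while the C1–C6 bond of the six-membered ring opens, a net four-atom enlargement. The single new stereocentre C8 is controlled by the chair transition state with both ring bonds equatorial, in which the (E)-enol ether places its oxygen equatorial and its hydrogen axial, so the two centres of 15 that are destroyed are relayed to (8S). The selectivities required are chair over boat, [3,3] shift over [1,3] shift or fragmentation, and survival of the beta-alkoxy enolate 17; the trans-diequatorial alkenyl groups and the E geometry secure the chair, the vicinal methoxy group on C1 lowers the barrier, and cold protonation with AcOH traps the enolate at C7 before the C8 oxygen can be expelled. The ring alkene cannot change geometry and is delivered as cis C4=C5, the isopropenyl group becomes the C1=C10 methyl enol ether (C2 and C9 anti), and C6 and C1 emerge as a free ketone and a masked ketone.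

Step 10
Reactants: 19 ethyl 3-bromo-2-oxopropanoate
Product: 20 ethyl 3-acetoxy-2-oxopropanoate
Conditions: KOAc, acetone, 23 °C
Reagents that add atoms: potassium acetate ([K+].CC(=O)[O-])
Why: SN2 displacement of the activated primary bromide alpha to the ketone by acetate (carboxylate alkylation).

Step 11
Reactants: 18 (2Z,6Z,9S)-6-methoxy-9-[(4-methoxybenzyl)oxy]-3,7-dimethylcyclodeca-2,6-dien-1-one; 20 ethyl 3-acetoxy-2-oxopropanoate
Product: 22 ethyl (1(10)Z,4Z,8S)-13-acetoxy-11-hydroxy-1-methoxy-8-[(4-methoxybenzyl)oxy]-6-oxogermacra-1(10),4-dien-12-oate, via lithium enolate 21 (not isolated)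
Conditions: LDA, THF, −78 °C; then 20, −78 °C; then AcOH, −78 °C
Reagents that add atoms: none
Why: Kinetic deprotonation at C7, the only sp3 alpha-carbon of the C6 ketone while C1 stays masked as its enol ether, and aldol addition of the lithium enolate to the highly electrophilic keto carbonyl bring in C11–C13 with the acetate already in place; the two new centres (C7, C11) are cancelled in step 12.

Step 12
Reactants: 22 ethyl (1(10)Z,4Z,8S)-13-acetoxy-11-hydroxy-1-methoxy-8-[(4-methoxybenzyl)oxy]-6-oxogermacra-1(10),4-dien-12-oate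
Product: 24 ethyl (1(10)Z,4Z,7(11)Z,8S)-13-acetoxy-1-methoxy-8-[(4-methoxybenzyl)oxy]-6-oxogermacra-1(10),4,7(11)-trien-12-oate, via tertiary mesylate 23 (not isolated)
Conditions: MsCl, Et3N, DMAP (cat.), CH2Cl2, −20 → 23 °C
Reagents that add atoms: none
Why: Mesylation of the tertiary aldol hydroxyl and E1cB elimination through the C6 enolate create the tetrasubstituted C7=C11 bond; the isomer with the ester cis to C6 is expected to prevail because the ester carbonyl can associate with the enolate counter-ion while the CH2OAc arm faces the C8 methine hydrogen.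

Step 13
Reactants: 24 ethyl (1(10)Z,4Z,7(11)Z,8S)-13-acetoxy-1-methoxy-8-[(4-methoxybenzyl)oxy]-6-oxogermacra-1(10),4,7(11)-trien-12-oate
Product: 27 (4Z,6R,8S,10R)-13-acetoxy-8-[(4-methoxybenzyl)oxy]-1-oxogermacra-4,7(11)-dien-12,6-olide, via hydroxy ester 25 (not isolated), via lactone enol ether 26 (not isolated)
Conditions: Zn(BH4)2, Et2O, −30 °C; then 1 M aq. HCl–THF, 23 °C
Reagents that add atoms: water (O)
Why: Zinc borohydride reduces the C6 ketone 1,2 through a chelate between the carbonyl and the C8 ether oxygens (1,3-syn chelation-controlled reduction), hydride entering the face remote from ring carbon C9 so that O6 becomes cis to O8; the hydroxy ester closes to the butenolide by 5-exo-trig lactonisation, and the aqueous acid hydrolyses the methyl enol ether to the C1 ketone and is continued until C10 has reached its equilibrium configuration.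

Step 14
Reactants: 27 (4Z,6R,8S,10R)-13-acetoxy-8-[(4-methoxybenzyl)oxy]-1-oxogermacra-4,7(11)-dien-12,6-olide
Product: 28 (4Z,6R,8S,10R)-13-acetoxy-8-hydroxy-1-oxogermacra-4,7(11)-dien-12,6-olide
Conditions: DDQ, CH2Cl2–pH 7 buffer, 0 °C
Reagents that add atoms: none
Why: Oxidative cleavage of the 4-methoxybenzyl ether by DDQ (oxidation to the benzylic oxocarbenium ion and hydrolysis), placed after the enol ether has gone because that group would also be oxidised.

Step 15
Reactants: 28 (4Z,6R,8S,10R)-13-acetoxy-8-hydroxy-1-oxogermacra-4,7(11)-dien-12,6-olide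
Product: 29 (4R,5S,6S,8S,10R)-13-acetoxy-4,5-epoxy-8-hydroxy-1-oxogermacr-7(11)-en-12,6-olide
Conditions: VO(acac)2 (5 mol %), tBuOOH, CH2Cl2, 0 → 23 °C
Reagents that add atoms: tert-butyl hydroperoxide (CC(C)(C)OO)
Why: Hydroxyl-directed epoxidation (vanadium-catalysed, with tBuOOH): the vanadate ester at O8, which lies on the same ring face as O6, delivers oxygen to the C4=C5 face turned toward C8, so the cis geometry is retained and the epoxide forms cis to O6 and O8, while the electron-poor butenolide alkene is inert.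

Step 16
Reactants: 30 ethyl 2-(hydroxymethyl)prop-2-enoate
Product: 31 ethyl 2-{[(tert-butyldimethylsilyl)oxy]methyl}prop-2-enoate
Conditions: TBSCl, imidazole, CH2Cl2, 0 → 23 °C
Reagents that add atoms: tert-butyldimethylsilyl chloride (CC(C)(C)[Si](C)(C)Cl)
Why: Silylation of the primary alcohol (silyl ether protection) masks the hydroxyl that must stay free in the target.

Step 17
Reactants: 31 ethyl 2-{[(tert-butyldimethylsilyl)oxy]methyl}prop-2-enoate
Product: 32 2-{[(tert-butyldimethylsilyl)oxy]methyl}prop-2-enoic acid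
Conditions: LiOH, THF–H2O, 0 °C; then 1 M aq. HCl to pH 4
Reagents that add atoms: lithium hydroxide ([Li+].[OH-])
Why: Saponification of the ethyl ester; the primary silyl ether survives the cold basic medium and the mild acidification.

Step 18
Reactants: 29 (4R,5S,6S,8S,10R)-13-acetoxy-4,5-epoxy-8-hydroxy-1-oxogermacr-7(11)-en-12,6-olide; 32 2-{[(tert-butyldimethylsilyl)oxy]methyl}prop-2-enoic acid
Product: 33 (4R,5S,6S,8S,10R)-13-acetoxy-8-({2-[(tert-butyldimethylsilyloxy)methyl]prop-2-enoyl}oxy)-4,5-epoxy-1-oxogermacr-7(11)-en-12,6-olide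
Conditions: EDC·HCl, DMAP (cat.), CH2Cl2, 0 → 23 °C
Reagents that add atoms: none
Why: Steglich esterification (carbodiimide activation, DMAP acyl transfer) of the secondary allylic C8 hydroxyl; no stereocentre is involved and the cold, near-neutral medium limits acetyl migration from O13 and epimerisation at C10.

Step 19
Reactants: 33 (4R,5S,6S,8S,10R)-13-acetoxy-8-({2-[(tert-butyldimethylsilyloxy)methyl]prop-2-enoyl}oxy)-4,5-epoxy-1-oxogermacr-7(11)-en-12,6-olide
Product: 34 (4R,5S,6S,8S,10R)-13-acetoxy-4,5-epoxy-8-{[2-(hydroxymethyl)prop-2-enoyl]oxy}-1-oxogermacr-7(11)-en-12,6-olide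
Conditions: HF·pyridine, pyridine, THF, 0 °C
Reagents that add atoms: none
Why: Buffered fluoride cleavage of the primary silyl ether (desilylation) leaves the epoxide, acetate, acrylate and butenolide untouched and releases the target.

Compound list
1 | 4,4-dimethoxycyclohexa-2,5-dien-1-one | COC1(OC)C=CC(=O)C=C1 | starting material
2 | isopropenylmagnesium bromide | CC(=C)[Mg]Br | starting material
3 | 4,4-dimethoxy-1-(prop-1-en-2-yl)cyclohexa-2,5-dien-1-ol | CC(=C)C1(O)C=CC(OC)(OC)C=C1 | intermediate
4 | 3,3,6-trimethoxy-6-(prop-1-en-2-yl)cyclohexa-1,4-diene | CC(=C)C1(OC)C=CC(OC)(OC)C=C1 | intermediate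
5 | 4-methoxy-4-(prop-1-en-2-yl)cyclohexa-2,5-dien-1-one | CC(=C)C1(OC)C=CC(=O)C=C1 | intermediate
6 | (S)-4-methoxy-4-(prop-1-en-2-yl)cyclohex-2-en-1-one | C1=CC(=O)CC[C@@]1(OC)C(C)=C | intermediate
7 | (4S)-4-methoxy-1-methyl-4-(prop-1-en-2-yl)cyclohex-2-en-1-ol (both C1 epimers) | C1=CC(C)(O)CC[C@@]1(OC)C(C)=C | intermediate
8 | (R)-6-methoxy-3-methyl-6-(prop-1-en-2-yl)cyclohex-2-en-1-one | O=C1C=C(C)CC[C@@]1(OC)C(C)=C | intermediate
9 | 4-methoxybenzyl alcohol | COc1ccc(CO)cc1 | starting material
10 | trichloroethylene | ClC=C(Cl)Cl | starting material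
11 | 1-{[(E)-1,2-dichloroethenyl]oxymethyl}-4-methoxybenzene | Cl/C=C(\OCc1ccc(OC)cc1)Cl | intermediate
12 | lithium [(4-methoxybenzyl)oxy]acetylide | [Li]C#COCc1ccc(OC)cc1 | intermediate
13 | bromomagnesium [(4-methoxybenzyl)oxy]acetylide | Br[Mg]C#COCc1ccc(OC)cc1 | intermediate
14 | (1R,6R)-6-methoxy-1-{[(4-methoxybenzyl)oxy]ethynyl}-3-methyl-6-(prop-1-en-2-yl)cyclohex-2-en-1-ol | O[C@@]1(C#COCc2ccc(OC)cc2)C=C(C)CC[C@@]1(OC)C(C)=C | intermediate
15 | (1R,6R)-6-methoxy-1-{(E)-2-[(4-methoxybenzyl)oxy]ethenyl}-3-methyl-6-(prop-1-en-2-yl)cyclohex-2-en-1-ol (target locants: carbinol carbon = C6, methoxy carbon = C1) | O[C@@]1(/C=C/OCc2ccc(OC)cc2)C=C(C)CC[C@@]1(OC)C(C)=C | intermediate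
16 | potassium alkoxide of 15 | [K+].[O-][C@@]1(/C=C/OCc2ccc(OC)cc2)C=C(C)CC[C@@]1(OC)C(C)=C | intermediate
17 | potassium C6=C7 enolate of 18 (C5 and C8 anti) | C1/C(C)=C\C([O-])=C\[C@@H](OCc2ccc(OC)cc2)C/C(C)=C(OC)/C1.[K+] | intermediate
18 | (2Z,6Z,9S)-6-methoxy-9-[(4-methoxybenzyl)oxy]-3,7-dimethylcyclodeca-2,6-dien-1-one (C6 ketone, cis C4=C5, C1=C10 enol ether with C2 and C9 anti, 8S) | C1/C(C)=C\C(=O)C[C@@H](OCc2ccc(OC)cc2)C/C(C)=C(OC)/C1 | intermediate
19 | ethyl 3-bromo-2-oxopropanoate | CCOC(=O)C(=O)CBr | starting material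
20 | ethyl 3-acetoxy-2-oxopropanoate | CCOC(=O)C(=O)COC(C)=O | intermediate
21 | lithium C6=C7 enolate of 18 | C1/C(C)=C\C(O[Li])=C[C@@H](OCc2ccc(OC)cc2)C/C(C)=C(OC)/C1 | intermediate
22 | ethyl (1(10)Z,4Z,8S)-13-acetoxy-11-hydroxy-1-methoxy-8-[(4-methoxybenzyl)oxy]-6-oxogermacra-1(10),4-dien-12-oate (C7 and C11 epimers) | C1/C(C)=C\C(=O)C(C(O)(COC(C)=O)C(=O)OCC)[C@@H](OCc2ccc(OC)cc2)C/C(C)=C(OC)/C1 | intermediate
23 | 11-methanesulfonate of 22 | C1/C(C)=C\C(=O)C(C(OS(C)(=O)=O)(COC(C)=O)C(=O)OCC)[C@@H](OCc2ccc(OC)cc2)C/C(C)=C(OC)/C1 | intermediate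
24 | ethyl (1(10)Z,4Z,7(11)Z,8S)-13-acetoxy-1-methoxy-8-[(4-methoxybenzyl)oxy]-6-oxogermacra-1(10),4,7(11)-trien-12-oate (ester cis to C6) | C1/C(C)=C\C(=O)/C(=C(/COC(C)=O)C(=O)OCC)[C@@H](OCc2ccc(OC)cc2)C/C(C)=C(OC)/C1 | intermediate
25 | ethyl (1(10)Z,4Z,7(11)E,6R,8S)-13-acetoxy-6-hydroxy-1-methoxy-8-[(4-methoxybenzyl)oxy]germacra-1(10),4,7(11)-trien-12-oate (ester cis to C6, O6 cis to O8) | C1/C(C)=C\[C@@H](O)/C(=C(/COC(C)=O)C(=O)OCC)[C@@H](OCc2ccc(OC)cc2)C/C(C)=C(OC)/C1 | intermediate
26 | (1(10)Z,4Z,6R,8S)-13-acetoxy-1-methoxy-8-[(4-methoxybenzyl)oxy]germacra-1(10),4,7(11)-trien-12,6-olide | C1/C(C)=C\[C@H]2OC(=O)C(COC(C)=O)=C2[C@@H](OCc3ccc(OC)cc3)C/C(C)=C(OC)/C1 | intermediate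
27 | (4Z,6R,8S,10R)-13-acetoxy-8-[(4-methoxybenzyl)oxy]-1-oxogermacra-4,7(11)-dien-12,6-olide | COc1ccc(CO[C@H]2C[C@@H](C)C(=O)CC/C(C)=C\[C@H]3OC(=O)C(COC(C)=O)=C23)cc1 | intermediate
28 | (4Z,6R,8S,10R)-13-acetoxy-8-hydroxy-1-oxogermacra-4,7(11)-dien-12,6-olide | O[C@H]1C[C@@H](C)C(=O)CC/C(C)=C\[C@H]2OC(=O)C(COC(C)=O)=C12 | intermediate
29 | (4R,5S,6S,8S,10R)-13-acetoxy-4,5-epoxy-8-hydroxy-1-oxogermacr-7(11)-en-12,6-olide | O[C@H]1C[C@@H](C)C(=O)CC[C@@]2(C)O[C@H]2[C@H]2OC(=O)C(COC(C)=O)=C12 | intermediate
30 | ethyl 2-(hydroxymethyl)prop-2-enoate | CCOC(=O)C(=C)CO | starting material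
31 | ethyl 2-{[(tert-butyldimethylsilyl)oxy]methyl}prop-2-enoate | CCOC(=O)C(=C)CO[Si](C)(C)C(C)(C)C | intermediate
32 | 2-{[(tert-butyldimethylsilyl)oxy]methyl}prop-2-enoic acid | C=C(CO[Si](C)(C)C(C)(C)C)C(=O)O | intermediate
33 | (4R,5S,6S,8S,10R)-13-acetoxy-8-({2-[(tert-butyldimethylsilyloxy)methyl]prop-2-enoyl}oxy)-4,5-epoxy-1-oxogermacr-7(11)-en-12,6-olide | C=C(CO[Si](C)(C)C(C)(C)C)C(=O)O[C@H]1C[C@@H](C)C(=O)CC[C@@]2(C)O[C@H]2[C@H]2OC(=O)C(COC(C)=O)=C12 | intermediate
34 | (4R,5S,6S,8S,10R)-13-acetoxy-4,5-epoxy-8-{[2-(hydroxymethyl)prop-2-enoyl]oxy}-1-oxogermacr-7(11)-en-12,6-olide (CNP0258719.1) | C=C(CO)C(=O)O[C@H]1C[C@@H](C)C(=O)CC[C@@]2(C)O[C@H]2[C@H]2OC(=O)C(COC(C)=O)=C12 | target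

Total step count: 19. Longest linear sequence: 15 steps (steps 1–5, 7–9, 11–15, 18, 19).

Steps most likely to fail

First, step 9. The dissociated beta-alkoxy enolate may expel the C8 oxygen substituent before it is protonated, or the alkoxide may fragment or undergo a [1,3] shift instead of the [3,3] shift. The fallback runs the same ring enlargement on the neutral silyl ether, where no free enolate is formed. Setting out from 15, the tertiary alcohol is silylated (N-trimethylsilylimidazole, CH2Cl2) to the trimethylsilyl ether of 15, F1. Heating (toluene, about 180 °C, sealed base-washed tube) should effect the thermal siloxy-Cope rearrangement through the same chair to the C6 trimethylsilyl enol ether of 18, F2. TBAF–AcOH in THF at −78 °C then releases the ketone, and the route is rejoined at 18.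

Second, step 12. The elimination may place the ester trans to C6 (wrong alkene geometry), after which the reduced product cannot lactonise. The fallback closes the lactone before the alkene is made, so that no geometry has to be controlled. Setting out from 22, Zn(BH4)2 reduction of the C6 ketone (again through the C8 ether chelate) and spontaneous lactonisation should give (1(10)Z,4Z,8S)-13-acetoxy-11-hydroxy-1-methoxy-8-[(4-methoxybenzyl)oxy]germacra-1(10),4-dien-12,6-olide, F3. Dehydration of this tertiary alpha-hydroxy lactone (SOCl2–pyridine where H7 and the hydroxyl are anti, Burgess reagent where they are syn) gives the butenolide, and the route is rejoined at 26, which then enters the acid stage of step 13.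

Third, step 13. Equilibration under acid may leave C10 mainly in the unwanted configuration. The fallback sets this centre kinetically instead of thermodynamically. Setting out from 26 (isolated by a buffered work-up of the reduction), NBS in aqueous THF at 0 °C converts the enol ether into 13-acetoxy-10-bromo-8-[(4-methoxybenzyl)oxy]-1-oxogermacra-4,7(11)-dien-12,6-olide, F4. SmI2 in THF at −78 °C generates the C1–C10 samarium enolate regiospecifically, and a hindered phenol (2,6-di-tert-butyl-4-methylphenol) protonates it at low temperature, after which no equilibrating acid or base is applied. The route is rejoined at 27.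

Further compounds
F1 | step 9 | trimethylsilyl ether of 15 | C[Si](C)(C)O[C@@]1(/C=C/OCc2ccc(OC)cc2)C=C(C)CC[C@@]1(OC)C(C)=C
F2 | step 9 | C6 trimethylsilyl enol ether of 18 (C6=C7, C5 and C8 anti) | C1/C(C)=C\C(O[Si](C)(C)C)=C\[C@@H](OCc2ccc(OC)cc2)C/C(C)=C(OC)/C1
F3 | step 12 | (1(10)Z,4Z,8S)-13-acetoxy-11-hydroxy-1-methoxy-8-[(4-methoxybenzyl)oxy]germacra-1(10),4-dien-12,6-olide (C7 and C11 epimers) | C1/C(C)=C\[C@H]2OC(=O)C(O)(COC(C)=O)C2[C@@H](OCc3ccc(OC)cc3)C/C(C)=C(OC)/C1
F4 | step 13 | 13-acetoxy-10-bromo-8-[(4-methoxybenzyl)oxy]-1-oxogermacra-4,7(11)-dien-12,6-olide (C10 epimers) | COc1ccc(CO[C@H]2CC(C)(Br)C(=O)CC/C(C)=C\[C@H]3OC(=O)C(COC(C)=O)=C23)cc1
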